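Readings and results were computed with constants of no real substance.

Read the flask at 2.5 d, past the last dusk reading at 50.0 h, and decide what one more move can buy.

all flasks: substrate 0.020 M

|  | coupling partner | temperature | remark | time |
|---|---|---|---|---|
| dusk | 1.5 equiv | 50 °C | the very flask that is asked about, followed so far |  |
| noon | 1.5 equiv | 56 °C | run made earlier |  |
| flask | 1.50 equiv | 50 °C |  | 2.5 d |

- dusk (time / h: product / %, substrate / %): 4.00: 19.4, 58.3; 6.00: 30.0, 54.1; 8.00: 36.1, 49.9; 15.0: 53.3, 45.1; 20.0: 56.8, 42.1; 30.0: 60.3, 39.3; 50.0: 60.7, 39.0
- noon (time / h: product / %, substrate / %): 4.00: 38.0, 48.7; 6.00: 48.0, 43.0; 8.00: 55.2, 41.7; 15.0: 60.0, 36.6; 20.0: 63.8, 34.5; 30.0: 66.1, 32.5; 50.0: 66.7, 34.4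

(scatter of a reading: 1 percentage point)

- elm: at 2.5 d add coupling partner, 100% of the amount charged, then wait 30 h
- larch: at 2.5 d raise the temperature by 15 K, then wait 30 h
- maple: at 2.5 d take out 90% of the product then present, then wait 30 h
- oak: change nothing and wait 30 h more

- product taken out counts as made
- additions bring no volume worth counting

- product, in percent of the substrate first charged, at 2.5 d
- what to do for the largest gain in product; "none" if nothing gains more than 2 percentage points (elm / larch / maple / oak / none)
- product present, with what was taken out counted in, in percent of the substrate first charged, after elm
- product present, with what was taken out counted in, in percent of the substrate first charged, after maple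

Start from the dusk run. Substrate has flattened, from 39.3% at 30.0 h to 39.0% at 50.0 h, and product reads 60.7%, so commit to that figure for now. The balance lacks 0.3 percentage points, less than the 2 points an option must bring, so expect no useful rise from waiting, and none from heat or product removal if substrate has stopped for lack of coupling partner. Take coupling partner as the limiting reagent despite its excess, and assume a side route that consumes it pairwise.

Follow one partner molecule to its fork: it meets substrate or another partner. Its coupling share, read from the last dusk substrate with the partner taken as used up, is 40.7%, which makes the odds 0.685. Define the fork constant, the coupling odds divided by the ratio of substrate to partner at charging, and read 1.03 at dusk and 1.20 at noon.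

Elm is the move to test. At a constant share, the new charge would couple 61.0%, more than the substrate present. That link is weak, since this charge meets 0.260 substrate per partner against 0.667 at charging. Reforge it: the odds fall to 0.267, the share to 21.1%, and the reckoning puts product at 92.3% once that partner has reacted.

The forecast gives 60.8% now, elm as the move, 88% after it, below my figure, and 60.8% after maple, on the ground “So the flask is out of partner.”

The flask gives 61.4% now, with 0.0802% of its partner charge left at 60.0 h. Elm gains 27 points, against 0.17 points for larch, 0.16 points for maple and 0.16 points for oak, so the best move is elm. It reaches 88.8%, and maple reaches 61.5%.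

    substrate + coupling partner → intermediate (k = 0.170 M⁻¹ min⁻¹, Ea = 80.0 kJ mol⁻¹)
    intermediate → product (k = 0.00440 min⁻¹, Ea = 101 kJ mol⁻¹)
    2 coupling partner → homo dimer (k = 0.160 M⁻¹ min⁻¹, Ea = 52.0 kJ mol⁻¹)
    (constants at 50 °C)

Elm ends 3.5 points below the fork figure. Now carry the constant to the neighbouring flask at 35 °C, 15 K below dusk, which is 2.50 dusk-to-noon steps. Stepping down gives 0.697, odds of 0.465 and substrate used of 47.6%. That flask has used 45.7% of its substrate at 60.0 h, with 2.4% of its partner charge left. In that flask at 35 °C, intermediate holds 7.31% and product stands at 38.4%.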